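Atom numbers C1–C23 are those of the target (ring A: C1–C5 and C10; ring B: C5–C10; chain C11–C23). "β" means the face of ring B that carries CH3-10. Compound numbers are those of the steps below.

## Analysis of the target

Myrrhanone B (35) is a bicyclic triterpenoid: a decalin that carries at C9 an unbranched C13 chain with three (E)-trisubstituted alkenes (C13=C14, C17=C18, C21=C22) and ends in an α-methyl-α,β-unsaturated acid (C23). Ring A holds the C3 ketone next to the C4 gem-dimethyl group, and ring B holds the tertiary C8 carbinol. The four stereocentres are fused or contiguous: C5 (S) and C10 (S) place H-5 and CH3-10 on the same face, so the decalin is cis-fused; C9 (R) places the chain on that same β face; C8 (R) has its methyl β and its hydroxyl α, trans to the chain. C8 and C10 are fully substituted and C9 lies between them, so the C9–C11 bond has to be made at a doubly neopentyl carbon. Sensitive groups are the tertiary alcohol (elimination under acid), the 1,5-polyene (acid-induced cyclisation, electrophilic oxidants, hydrogenation) and the enoic acid, so the chain should arrive late and the last steps must be mild. The difficulty is to fix the absolute configuration of a cis-fused 4,4,10-trimethyl decalin and to relay it to C9 and C8. The feature used is that C5 with its attached C4, the C8 methyl on a ring-B alkene and a carbonyl at C9 are the skeleton of (S)-carvone 1: ring B is the carvone ring, and the isopropenyl group is C4 with one methyl and a CH2 that becomes the second methyl when the C3–C4 bond closes ring A.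

## Retrosynthetic reasoning

**35 back to 32.** The acid and the C3 ketone are taken back to alcohols (34, 33) and these to the bis-silyl ether 32. This keeps both electrophilic carbonyls and the acidic proton out of every earlier intermediate. Forward, two oxidations must leave the tertiary C8 carbinol and the chain alkenes alone.

**32 back to 29.** A carbonyl is placed at C7 (removed forward through tosylhydrazone 30). It is put there because a C7 ketone conjugated to C8=C9 is the one function that makes C9 electrophilic and C8 nucleophilic at once. Forward, C7 must be reduced to CH2 without loss of the neighbouring hydroxyl.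

**29 back to 15 and 25.** The C8–O and C9–C11 bonds are cut, through silyl enol ether 27. C9–C11 is chosen because it divides 35 into a ring piece and the complete chain, whose alkenes and C23 oxygen are then made on an acyclic compound. A cut at C11–C12 or C12–C13 would leave a short stub to be elaborated on the hindered ring. Forward, the organometallic 26 must add to C9 of enone 15 on the face of CH3-10, and oxygen must enter C8 opposite to the new chain.

**15 back to 10.** The enone is transposed: the C7 carbonyl with C8=C9 comes from the C9 carbonyl with C7=C8, through silyl ether 11, epoxy ketone 12 and allylic alcohol 14. The gain is that 10 has its oxygen at C9, where carvone has it. Forward, three steps shift it to C7.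

**10 back to 9 (key).** C3–C4 is cut. It is the only ring-A bond whose scission leaves both fragments as simple substituents on ring B, an isopropenyl group at C5 and a 3-oxopropyl arm at C10. It also makes the quaternary C4 a radical centre, where crowding matters little. Forward, hydrogen must add to the CH2 of the isopropenyl group and the C4 radical must attack the aldehyde carbon.

**9 back to 1 and 2.** The arm is taken back to an allyl group (8, 6), and the C10–CH3 and C10–C1 bonds are cut (6, 4). Both are alkylations at the α′ carbon of 1. Forward, the order (allyl first, methyl second) decides that methyl ends trans and the arm cis to the isopropenyl group, which is what a cis fusion needs.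

**25 back to 16.** The chain is farnesol 16 plus one carbon at C11 and an oxygen at C23. C11–C12 is cut (methylenation of enal 21, hydroboration of tetraene 22 to alcohol 24) and the C23–O bond is cut (allylic oxidation of acetate 17 to 18). Compound 16 supplies all three (E)-alkenes, so no alkene geometry has to be created.

## Alternatives that were turned down

**Alternative 1:** Anionic oxy-Cope route.
- Disconnection: the ring-A bond C1–C10 of octalone A1 is cut while a C3–C8 bond is added. This leads to the vinyl carbinol A2 on a bicyclo[2.2.2]octene, traced to 2,4,6-trimethylphenol A3 by dearomatising C-methylation, cycloaddition with a two-carbon dienophile and vinyl addition.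
- Forward key step: the potassium alkoxide of A2 undergoes a [3,3] shift through the boat that the bicycle enforces and gives A1 after protonation.
- For: the cis fusion is a geometric necessity. Ring A arrives with the C3 ketone and the gem-dimethyl group in place, so there are no C3 epimers and no question of which alkene accepts hydrogen. The decalin is reached in about as few steps as 10. On these points it is equal or stronger.
- Against: A3 is achiral, so the absolute configuration must come from an asymmetric cycloaddition of a dimerisation-prone cyclohexadienone or from a resolution. The vinyl nucleophile must add to a ketone flanked by a quaternary carbon with the right facial sense. A1 has no oxygen in ring B, so the chain-accepting enone needs an allylic oxidation at C7 and then carries two ketones (C3, C7) that must be told apart in the C8 hydroxylation and the C7 deoxygenation.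
- Comparison: the chosen route offers a secured absolute configuration from 1 and one carbonyl group per intermediate, because C3 leaves the key step as a carbinol that is simply silylated.

**Alternative 2:** Ketyl–olefin reclosure of ring B.
- Disconnection: C8–C9 of hydroxy ester A4 is cut to the keto enoate A5 (methyl ketone at C8, (E)-enoate C9=C11 on C10). A5 would come from (S)-Wieland–Miescher ketone A6 by gem-dimethylation, setting of C5, oxidative opening of ring B and two chain extensions.
- Forward key step: one-electron reduction of the C8 ketone of A5 gives a ketyl that adds 6-exo to C9 and closes ring B.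
- For: the tertiary carbinol and the C9 centre form together, directly in the final oxidation pattern, with the hydroxyl trans to the arm as is usual for chelated ketyl–enoate closures. No carbonyl transposition and no C7 deoxygenation are needed. Here it is clearly stronger than the chosen route.
- Against: ring B of A6 has to be destroyed and rebuilt, which costs more steps than it saves. The cis relation of H-5 and CH3-10 must be created against the usual trans preference of reductions in the 4,4-dimethyl series. The closure must select one of four diastereomers with both reacting arms on freely rotating tethers. A4 carries only C11–C12, so the rest of the chain must be joined at C12–C13 next to a trisubstituted alkene, by an sp3–sp2 coupling or a poorly selective olefination.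
- Comparison: the chosen route keeps ring B intact from 1 and joins the whole chain in one bond (C9–C11); it accepts the transposition and the deoxygenation as the price.

**Alternative 3:** Diels–Alder annulation of ring A.
- Disconnection: C1–C10 and C4–C5 of silyl enol ether A7 are cut to 2-methylcyclohex-2-enone A8 and the 2-silyloxydiene A9 that carries both C4 methyls.
- Forward key step: a chiral Lewis acid activates A8, and suprafacial [4+2] addition gives the cis fusion with the C3 oxygen and the gem-dimethyl group in place.
- For: it is the most convergent entry to the decalin (two bonds and both fusion centres in one step). Its enantiocontrol is catalytic and independent of a chiral pool, and the C3 oxygen arrives regiodefined. On step count to the bicycle it is stronger.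
- Against: the reacting terminus C4 of A9 is fully substituted, so one methyl points into the diene in the s-cis form; such dienes react slowly and tend to give open-chain Mukaiyama–Michael products. A8 is an α-substituted cyclic enone and a weak dienophile, so the hindered C4–C5 bond would form under forcing conditions where enantioselection is least reliable. A7 has neither the C8 methyl nor any handle at C7/C8, so methylation, oxygenation and conversion of the C9 ketone into the chain-bearing CH would still follow.
- Comparison: the chosen route builds the quaternary C4 by an intramolecular tertiary-radical addition (C3–C4), which is insensitive to that crowding, and takes the C8 methyl and the ring-B unsaturation ready-made from 1.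

Key step: step 5

Assumption 1: the C3 carbinol of step 5 is carried as whichever epimer (or mixture) forms, because C3 is oxidised in step 23; compounds 10–33 are written as the 3S epimer.
Assumption 2: other centres that are destroyed again within the route (C10 of 4, C7 and C8 of 12, C7 of 14 and 31) are written as the expected epimer or left open, as said in the compound list.

## Route

Step 1
Reactants: 1 (S)-(+)-carvone; 2 allyl bromide
Product: 4 (5S)-2-methyl-6-(prop-2-en-1-yl)-5-(prop-1-en-2-yl)cyclohex-2-en-1-one (5,6-trans major), via lithium dienolate 3 (not isolated)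
Conditions: LiN(i-Pr)2 (LDA), THF, −78 °C; then 2, −78 → 0 °C
Reagents that add atoms: none
Why: LiN(i-Pr)2 removes the kinetic α′ proton of 1 (the future C10) to give the cross-conjugated dienolate 3, which is C-allylated by the reactive allylic halide (enolate alkylation); the new centre may form as a mixture because it is planarised again in step 2.

Step 2
Reactants: 4 6-allylcarvone
Product: 6 (5R,6S)-6-allyl-2,6-dimethyl-5-(prop-1-en-2-yl)cyclohex-2-en-1-one, via lithium enolate 5 (not isolated)
Conditions: LiN(i-Pr)2, THF, −78 °C; then MeI, −78 → 0 °C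
Reagents that add atoms: iodomethane, CI
Why: The tetrasubstituted enolate 5 is methylated on the face away from the neighbouring isopropenyl group (enolate alkylation under 1,2-induction), so the methyl ends trans and the allyl arm cis to isopropenyl; this sets C10 from C5 and is the arrangement a cis ring fusion requires.

Step 3
Reactants: 6 allyl methyl ketone
Product: 8 (5R,6S)-6-(3-hydroxypropyl)-2,6-dimethyl-5-(prop-1-en-2-yl)cyclohex-2-en-1-one, via alkyl(disiamyl)borane 7 (not isolated)
Conditions: Sia2BH (from BH3·SMe2 and 2-methylbut-2-ene), THF, 0 °C; then NaBO3·4H2O, H2O, rt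
Reagents that add atoms: sodium perborate, [Na+].[Na+].O[B-]1(O)OO[B-](O)(O)OO1
Why: Disiamylborane hydroborates the unhindered monosubstituted alkene much faster than the neopentyl 1,1-disubstituted isopropenyl group, the conjugated alkene or the hindered C9 carbonyl (anti-Markovnikov hydroboration), and perborate oxidises the C–B bond without the alkaline peroxide that would epoxidise the enone.

Step 4
Reactants: 8 keto alcohol
Product: 9 3-[(1S,6R)-1,3-dimethyl-2-oxo-6-(prop-1-en-2-yl)cyclohex-3-en-1-yl]propanal
Conditions: Dess–Martin periodinane, CH2Cl2, 0 °C → rt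
Reagents that add atoms: none
Why: Dess–Martin oxidation takes the primary alcohol to the aldehyde under neutral conditions and leaves both alkenes untouched; 9 is used promptly to avoid aldol side reactions.

Step 5
Reactants: 9 keto aldehyde
Product: 10 (4aR,6S,8aS)-6-hydroxy-2,5,5,8a-tetramethyl-4a,5,6,7,8,8a-hexahydronaphthalen-1(4H)-one (A/B-cis 3-hydroxy-4,4,8,10-tetramethyl-Δ7-octalin-9-one)
Conditions: Fe(acac)3 (30 mol%), PhSiH3, EtOH/HOCH2CH2OH (5:1), 60 °C, Ar
Reagents that add atoms: none
Why: The iron hydride formed from Fe(acac)3 and PhSiH3 transfers a hydrogen atom to the terminal CH2 of the isopropenyl group, which becomes the second C4 methyl and leaves a nucleophilic tertiary radical at C4. This radical adds to the aldehyde carbon C3 in a 6-exo-trig closure (C3–C4 bond, ring A), and the alkoxy radical is reduced by divalent iron and protonated by ethanol, which returns trivalent iron. The closest known reaction type is the Fe(acac)3/PhSiH3 hydrogen-atom-transfer radical cyclisation of alkene-tethered ketones and aldehydes to cyclic alcohols. No fusion centre is created: C5 and C10 already carry the isopropenyl group and the oxopropyl arm cis to each other, so only the cis-fused decalin can close. The one new stereocentre, C3, is set by a chair-like transition state with the carbonyl oxygen pseudoequatorial, but its sense depends on which chair of the cis system reacts and is irrelevant because C3 is oxidised in step 23. The step needs chemoselective hydrogen-atom transfer to the electron-rich 1,1-disubstituted alkene in the presence of the electron-poor trisubstituted enone, which the polarity of the metal hydride secures. It also needs the radical to find the aldehyde, which is the only acceptor within reach, since the enone could be attacked only in disfavoured 4-exo or 5-endo modes. A polar (cationic) closure would bond the CH2 terminus and give a seven-membered ring, so the radical mode is what makes C4 the bond-forming atom.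

Step 6
Reactants: 10 hydroxy enone
Product: 11 3-O-(tert-butyldimethylsilyl) ether of 10
Conditions: TBSOTf, 2,6-lutidine, CH2Cl2, 0 °C
Reagents that add atoms: tert-butyldimethylsilyl trifluoromethanesulfonate, CC(C)(C)[Si](C)(C)OS(=O)(=O)C(F)(F)F
Why: The silyl triflate silylates the hindered carbinol next to the gem-dimethyl group; the ether keeps C3 inert to hydrazine, organometallics and the later oxidant and is removed together with the C23 ether.

Step 7
Reactants: 11 silyloxy enone
Product: 12 7,8-epoxy-9-ketone (oxirane on the face of CH3-10)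
Conditions: 30% H2O2, NaOH (0.2 equiv), MeOH, 0 °C → rt
Reagents that add atoms: hydrogen peroxide, OO
Why: Weitz–Scheffer epoxidation: hydroperoxide adds to C7 of the enone and the enolate closes the oxirane, by analogy with carvone itself; entry on the open face (that of CH3-10, away from ring A) is expected, and the two new centres are not needed later.

Step 8
Reactants: 12 epoxy ketone
Product: 14 A/B-cis 3-(tert-butyldimethylsilyloxy)-4,4,8,10-tetramethyl-Δ8(9)-octalin-7-ol, via epoxy hydrazone 13 (not isolated)
Conditions: N2H4·H2O, AcOH (cat.), MeOH, 0 °C → rt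
Reagents that add atoms: none
Why: Wharton transposition: hydrazone 13 opens the oxirane at C8 and loses N2, which leaves the C8=C9 alkene and the C7 carbinol with its C–O bond unchanged; C9 becomes the alkene CH that the chain will attack.

Step 9
Reactants: 14 allylic alcohol
Product: 15 A/B-cis 3-(tert-butyldimethylsilyloxy)-4,4,8,10-tetramethyl-Δ8(9)-octalin-7-one
Conditions: Dess–Martin periodinane, CH2Cl2, rt
Reagents that add atoms: none
Why: Dess–Martin oxidation of the allylic alcohol gives the transposed enone; C10 is quaternary and C5 is not α to the carbonyl, so the ring fusion cannot epimerise.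

Step 10
Reactants: 16 (2E,6E)-farnesol
Product: 17 (2E,6E)-farnesyl acetate
Conditions: Ac2O, pyridine, DMAP (cat.), CH2Cl2, rt
Reagents that add atoms: acetic anhydride, CC(=O)OC(C)=O
Why: Acetylation protects the allylic hydroxyl and deactivates the neighbouring alkene towards the oxidant of step 11.

Step 11
Reactants: 17 farnesyl acetate
Product: 18 (2E,6E,10E)-12-hydroxy-3,7,11-trimethyldodeca-2,6,10-trien-1-yl acetate
Conditions: SeO2 (cat.), t-BuOOH, salicylic acid (cat.), CH2Cl2, 0 °C → rt
Reagents that add atoms: tert-butyl hydroperoxide, CC(C)(C)OO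
Why: Selenium dioxide allylic oxidation (ene reaction then [2,3]-shift, reoxidised by the hydroperoxide) attacks the most electron-rich terminal alkene and selects its (E)-methyl group, which gives the (E)-allylic alcohol that becomes C23; the reaction is stopped short of full conversion to limit over-oxidation.

Step 12
Reactants: 18 hydroxy acetate
Product: 19 (2E,6E,10E)-12-(tert-butyldimethylsilyloxy)-3,7,11-trimethyldodeca-2,6,10-trien-1-yl acetate
Conditions: TBSCl, imidazole, CH2Cl2, rt
Reagents that add atoms: tert-butyldimethylsilyl chloride, CC(C)(C)[Si](C)(C)Cl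
Why: Standard silylation of the primary allylic alcohol; the silyl ether survives base, Wittig, borane and Grignard chemistry.

Step 13
Reactants: 19 silyloxy acetate
Product: 20 (2E,6E,10E)-12-(tert-butyldimethylsilyloxy)-3,7,11-trimethyldodeca-2,6,10-trien-1-ol
Conditions: K2CO3 (cat.), MeOH, rt
Reagents that add atoms: none
Why: Base-catalysed transesterification removes the acetate and leaves the silyl ether.

Step 14
Reactants: 20 allylic alcohol
Product: 21 (2E,6E,10E)-12-(tert-butyldimethylsilyloxy)-3,7,11-trimethyldodeca-2,6,10-trienal
Conditions: Dess–Martin periodinane, CH2Cl2, 0 °C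
Reagents that add atoms: none
Why: Neutral Dess–Martin oxidation gives the (2E)-enal without E/Z equilibration.

Step 15
Reactants: 21 enal
Product: 22 tert-butyldimethyl{[(2E,6E,10E)-2,6,10-trimethyltrideca-2,6,10,12-tetraen-1-yl]oxy}silane
Conditions: Ph3PCH3Br, n-BuLi, THF, 0 °C; then 21, −78 °C → rt
Reagents that add atoms: methyltriphenylphosphonium bromide, C[P+](c1ccccc1)(c1ccccc1)c1ccccc1.[Br-]
Why: Wittig methylenation of the enal gives the terminal 1,3-diene; the trisubstituted alkene geometry is not touched.

Step 16
Reactants: 22 tetraene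
Product: 24 (3E,7E,11E)-13-(tert-butyldimethylsilyloxy)-4,8,12-trimethyltrideca-3,7,11-trien-1-ol, via alkyl(disiamyl)borane 23 (not isolated)
Conditions: Sia2BH (from BH3·SMe2 and 2-methylbut-2-ene), THF, 0 °C; then NaOH, 30% H2O2, 0 °C → rt
Reagents that add atoms: hydrogen peroxide, OO
Why: The dialkylborane adds only to the terminal monosubstituted alkene of the diene, boron at the CH2 end, and oxidation gives the homoallylic alcohol, so that one carbon (C11) has been added to the farnesyl skeleton.

Step 17
Reactants: 24 homoallylic alcohol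
Product: 25 {[(2E,6E,10E)-13-bromo-2,6,10-trimethyltrideca-2,6,10-trien-1-yl]oxy}(tert-butyl)dimethylsilane
Conditions: CBr4, PPh3, CH2Cl2, 0 °C
Reagents that add atoms: carbon tetrabromide, BrC(Br)(Br)Br
Why: Appel bromination of the primary alcohol under neutral conditions tolerates the allylic silyl ether and the alkenes.

Step 18
Reactants: 25 homoallylic bromide; 15 transposed enone
Product: 27 C7 trimethylsilyl enol ether carrying the C11–C23 chain at C9 (chain cis to CH3-10), via Grignard reagent 26 (not isolated)
Conditions: 25, Mg, THF, rt; then 15, CuBr·SMe2 (20 mol%), Me3SiCl, HMPA, THF, −78 → −40 °C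
Reagents that add atoms: chlorotrimethylsilane, C[Si](C)(C)Cl
Why: Copper-catalysed conjugate addition of the Grignard reagent, accelerated by Me3SiCl/HMPA, forms C9–C11 and traps the enolate as its silyl ether; addition should occur anti to the pseudoaxial C10–C1 bond, that is on the convex face bearing CH3-10, because the other face is screened by ring A (C1, or C4 with its methyls in the alternative half-chair), which sets C9 (R) from C10.

Step 19
Reactants: 27 silyl enol ether
Product: 29 8α-hydroxy-7-ketone (3,23-bis-silyl ether), via lithium enolate 28 (not isolated)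
Conditions: MeLi, THF, 0 °C; then 2-(phenylsulfonyl)-3-phenyloxaziridine, −78 °C
Reagents that add atoms: 2-(phenylsulfonyl)-3-phenyloxaziridine, O=S(=O)(N1OC1c1ccccc1)c1ccccc1
Why: MeLi cleaves the O–Si bond to give the regiodefined enolate 28, which is oxygenated at C8 by the N-sulfonyloxaziridine (enolate hydroxylation) on the face opposite to the pseudoaxial C9 chain, giving the α-hydroxyl (C8 S) with the methyl cis to the chain; the reagent does not epoxidise isolated alkenes at −78 °C.

Step 20
Reactants: 29 hydroxy ketone
Product: 30 C7 tosylhydrazone of 29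
Conditions: TsNHNH2, EtOH, 60 °C
Reagents that add atoms: p-toluenesulfonohydrazide, Cc1ccc(cc1)S(=O)(=O)NN
Why: Condensation at the only ketone gives the tosylhydrazone; no acid is added so that the α-ketol and the allylic silyl ether are not put at risk.

Step 21
Reactants: 30 tosylhydrazone
Product: 32 3,23-bis-O-(tert-butyldimethylsilyl) ether of the 3,8,23-triol (C7 = CH2), via C7 tosylhydrazine 31 (not isolated)
Conditions: catecholborane, CHCl3, 0 °C → rt; then NaOAc·3H2O, 60 °C
Reagents that add atoms: none
Why: Hydride from catecholborane adds to the C=N bond (31); acetate then induces loss of sulfinate and N2, which leaves CH2 at C7 under conditions too mild to hydroborate the chain alkenes or to ionise the tertiary alcohol.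

Step 22
Reactants: 32 bis-silyl ether
Product: 33 A/B-cis polypoda-13E,17E,21E-triene-3,8α,23-triol
Conditions: Bu4NF, THF, rt → 50 °C
Reagents that add atoms: none
Why: Fluoride cleaves both silyl ethers; warming is needed for the neopentyl C3 ether, and nothing in 32 is base-sensitive.

Step 23
Reactants: 33 triol
Product: 34 8α-hydroxy-3-oxo-13E,17E,21E-trien-23-al
Conditions: Dess–Martin periodinane, CH2Cl2, 0 °C → rt
Reagents that add atoms: none
Why: Dess–Martin periodinane oxidises the secondary C3 carbinol to the ketone (which removes the uncontrolled C3 centre) and the allylic C23 alcohol to the (E)-enal in one operation; the tertiary alcohol cannot react.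

Step 24
Reactants: 34 keto enal
Product: 35 myrrhanone B
Conditions: NaClO2, NaH2PO4, 2-methylbut-2-ene, t-BuOH/H2O, 0 °C → rt
Reagents that add atoms: sodium chlorite, [Na+].[O-]Cl=O
Why: Pinnick oxidation converts the enal into the acid without touching the ketone; the alkene scavenger removes HOCl before it can add to the chain alkenes, and the (E)-geometry is retained.

## Compound list

1 | (S)-(+)-carvone | CC1=CC[C@@H](CC1=O)C(C)=C | starting material
2 | allyl bromide | C=CCBr | starting material
3 | lithium cross-conjugated dienolate of 1 | [Li]OC1=C[C@@H](C(C)=C)CC=C1C | intermediate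
4 | (5S,6R)-2-methyl-6-(prop-2-en-1-yl)-5-(prop-1-en-2-yl)cyclohex-2-en-1-one (trans isomer drawn; the 6-epimer also serves) | O=C1C(C)=CC[C@H](C(C)=C)[C@H]1CC=C | intermediate
5 | lithium enolate of 4 | [Li]OC1=C(CC=C)[C@@H](C(C)=C)CC=C1C | intermediate
6 | (5R,6S)-6-allyl-2,6-dimethyl-5-(prop-1-en-2-yl)cyclohex-2-en-1-one (methyl trans, allyl cis to isopropenyl) | O=C1C(C)=CC[C@H](C(C)=C)[C@]1(C)CC=C | intermediate
7 | terminal bis(3-methylbutan-2-yl)borane from 6 | O=C1C(C)=CC[C@H](C(C)=C)[C@]1(C)CCCB(C(C)C(C)C)C(C)C(C)C | intermediate
8 | (5R,6S)-6-(3-hydroxypropyl)-2,6-dimethyl-5-(prop-1-en-2-yl)cyclohex-2-en-1-one | O=C1C(C)=CC[C@H](C(C)=C)[C@]1(C)CCCO | intermediate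
9 | 3-[(1S,6R)-1,3-dimethyl-2-oxo-6-(prop-1-en-2-yl)cyclohex-3-en-1-yl]propanal | O=C1C(C)=CC[C@H](C(C)=C)[C@]1(C)CCC=O | intermediate
10 | (4aR,6S,8aS)-6-hydroxy-2,5,5,8a-tetramethyl-4a,5,6,7,8,8a-hexahydronaphthalen-1(4H)-one (3S drawn, see assumption 1) | O=C1[C@@]2(C)CC[C@H](O)C(C)(C)[C@H]2CC=C1C | intermediate
11 | 3-O-tert-butyldimethylsilyl ether of 10 | O=C1[C@@]2(C)CC[C@H](O[Si](C)(C)C(C)(C)C)C(C)(C)[C@H]2CC=C1C | intermediate
12 | 7,8-epoxide of 11, oxirane oxygen cis to CH3-10 (expected face) | O=C1[C@@]2(C)CC[C@H](O[Si](C)(C)C(C)(C)C)C(C)(C)[C@H]2C[C@@H]3O[C@@]31C | intermediate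
13 | C9 hydrazone of 12 | NN=C1[C@@]2(C)CC[C@H](O[Si](C)(C)C(C)(C)C)C(C)(C)[C@H]2C[C@@H]3O[C@@]31C | intermediate
14 | A/B-cis 3-(tert-butyldimethylsilyloxy)-4,4,8,10-tetramethyl-Δ8(9)-octalin-7-ol, 7-OH cis to CH3-10 | CC1=C[C@@]2(C)CC[C@H](O[Si](C)(C)C(C)(C)C)C(C)(C)[C@H]2C[C@@H]1O | intermediate
15 | A/B-cis 3-(tert-butyldimethylsilyloxy)-4,4,8,10-tetramethyl-Δ8(9)-octalin-7-one | CC1=C[C@@]2(C)CC[C@H](O[Si](C)(C)C(C)(C)C)C(C)(C)[C@H]2CC1=O | intermediate
16 | (2E,6E)-farnesol | CC(C)=CCC/C(C)=C/CC/C(C)=C/CO | starting material
17 | (2E,6E)-farnesyl acetate | CC(C)=CCC/C(C)=C/CC/C(C)=C/COC(C)=O | intermediate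
18 | (2E,6E,10E)-12-hydroxy-3,7,11-trimethyldodeca-2,6,10-trien-1-yl acetate | CC(=O)OC/C=C(\C)CC/C=C(\C)CC/C=C(\C)CO | intermediate
19 | (2E,6E,10E)-12-(tert-butyldimethylsilyloxy)-3,7,11-trimethyldodeca-2,6,10-trien-1-yl acetate | CC(=O)OC/C=C(\C)CC/C=C(\C)CC/C=C(\C)CO[Si](C)(C)C(C)(C)C | intermediate
20 | (2E,6E,10E)-12-(tert-butyldimethylsilyloxy)-3,7,11-trimethyldodeca-2,6,10-trien-1-ol | OC/C=C(\C)CC/C=C(\C)CC/C=C(\C)CO[Si](C)(C)C(C)(C)C | intermediate
21 | (2E,6E,10E)-12-(tert-butyldimethylsilyloxy)-3,7,11-trimethyldodeca-2,6,10-trienal | O=C/C=C(\C)CC/C=C(\C)CC/C=C(\C)CO[Si](C)(C)C(C)(C)C | intermediate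
22 | tert-butyldimethyl{[(2E,6E,10E)-2,6,10-trimethyltrideca-2,6,10,12-tetraen-1-yl]oxy}silane | C=C/C=C(\C)CC/C=C(\C)CC/C=C(\C)CO[Si](C)(C)C(C)(C)C | intermediate
23 | terminal bis(3-methylbutan-2-yl)borane from 22 | CC(C)C(C)B(C(C)C(C)C)CC/C=C(\C)CC/C=C(\C)CC/C=C(\C)CO[Si](C)(C)C(C)(C)C | intermediate
24 | (3E,7E,11E)-13-(tert-butyldimethylsilyloxy)-4,8,12-trimethyltrideca-3,7,11-trien-1-ol | OCC/C=C(\C)CC/C=C(\C)CC/C=C(\C)CO[Si](C)(C)C(C)(C)C | intermediate
25 | {[(2E,6E,10E)-13-bromo-2,6,10-trimethyltrideca-2,6,10-trien-1-yl]oxy}(tert-butyl)dimethylsilane | BrCC/C=C(\C)CC/C=C(\C)CC/C=C(\C)CO[Si](C)(C)C(C)(C)C | intermediate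
26 | Grignard reagent of 25 | Br[Mg]CC/C=C(\C)CC/C=C(\C)CC/C=C(\C)CO[Si](C)(C)C(C)(C)C | intermediate
27 | C7 trimethylsilyl enol ether; chain at C9 cis to CH3-10; 3,23-bis-TBS | CC(C)(C)[Si](C)(C)OC/C(C)=C/CC/C(C)=C/CC/C(C)=C/CC[C@@H]1[C@@]2(C)CC[C@H](O[Si](C)(C)C(C)(C)C)C(C)(C)[C@H]2CC(O[Si](C)(C)C)=C1C | intermediate
28 | lithium C7 enolate from 27 | CC(C)(C)[Si](C)(C)OC/C(C)=C/CC/C(C)=C/CC/C(C)=C/CC[C@@H]1[C@@]2(C)CC[C@H](O[Si](C)(C)C(C)(C)C)C(C)(C)[C@H]2CC(O[Li])=C1C | intermediate
29 | 8α-hydroxy-7-ketone (8-CH3 β), 3,23-bis-TBS | CC(C)(C)[Si](C)(C)OC/C(C)=C/CC/C(C)=C/CC/C(C)=C/CC[C@@H]1[C@@]2(C)CC[C@H](O[Si](C)(C)C(C)(C)C)C(C)(C)[C@H]2CC(=O)[C@@]1(C)O | intermediate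
30 | C7 tosylhydrazone of 29 | CC(C)(C)[Si](C)(C)OC/C(C)=C/CC/C(C)=C/CC/C(C)=C/CC[C@@H]1[C@@]2(C)CC[C@H](O[Si](C)(C)C(C)(C)C)C(C)(C)[C@H]2CC(=NNS(=O)(=O)c3ccc(C)cc3)[C@@]1(C)O | intermediate
31 | C7 N′-tosylhydrazine from 30 (C7 not assigned; lost in the same flask) | CC(C)(C)[Si](C)(C)OC/C(C)=C/CC/C(C)=C/CC/C(C)=C/CC[C@@H]1[C@@]2(C)CC[C@H](O[Si](C)(C)C(C)(C)C)C(C)(C)[C@H]2CC(NNS(=O)(=O)c3ccc(C)cc3)[C@@]1(C)O | intermediate
32 | 3,23-bis-O-TBS ether of the A/B-cis 3,8α,23-triol | CC(C)(C)[Si](C)(C)OC/C(C)=C/CC/C(C)=C/CC/C(C)=C/CC[C@@H]1[C@@]2(C)CC[C@H](O[Si](C)(C)C(C)(C)C)C(C)(C)[C@H]2CC[C@@]1(C)O | intermediate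
33 | A/B-cis polypoda-13E,17E,21E-triene-3,8α,23-triol | OC/C(C)=C/CC/C(C)=C/CC/C(C)=C/CC[C@@H]1[C@@]2(C)CC[C@H](O)C(C)(C)[C@H]2CC[C@@]1(C)O | intermediate
34 | 8α-hydroxy-3-oxo-polypoda-13E,17E,21E-trien-23-al | O=C/C(C)=C/CC/C(C)=C/CC/C(C)=C/CC[C@@H]1[C@@]2(C)CCC(=O)C(C)(C)[C@H]2CC[C@@]1(C)O | intermediate
35 | myrrhanone B | C/C(=C\CC/C(C)=C/CC[C@@H]1[C@@]2(C)CCC(=O)C(C)(C)[C@H]2CC[C@@]1(C)O)CC/C=C(\C)C(=O)O | target

## Step count and least certain steps

Total step count: 24 (steps 1–9 ring piece, 10–17 chain, 18–24 union and end game).
Longest linear sequence: 16 steps (1–9 and 18–24, from 1); the chain branch is 15 steps (10–24).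

**Step 5 (key step).**
- Risk: the C4 radical may be reduced to an isopropyl group before it closes, the closure may revert by β-scission of the alkoxy radical if its reduction by iron is slow, or hydrogen-atom transfer to the enone may compete. All three reflect the lack of a fast trap in the iron system.
- Fallback (sets out from 6, returns at 10): Markovnikov addition of HBr (HBr/AcOH, 0 °C) to the isopropenyl group of 6 should give the tertiary bromide F1. The operations of steps 3 and 4 (Sia2BH then NaBO3·4H2O; Dess–Martin periodinane) would then give the bromo alcohol F2 and the bromo aldehyde F3. Bu3SnH/AIBN (benzene, 80 °C, slow addition) generates the same C4 radical from the C–Br bond, and the stannane traps the cyclised alkoxy radical at once. This is a known tin hydride 6-exo radical cyclisation onto an aldehyde and gives 10.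

**Step 18.**
- Risk: poor facial selectivity at C9 (entry of the chain on the face of C1 instead of that of CH3-10), or sluggish addition at the neopentyl β-carbon with competing 1,2-addition.
- Fallback (sets out from 14 and 20, returns at 32; it also replaces steps 9 and 19–21): 14, with its C7 hydroxyl cis to CH3-10 (its C7 epimer would first be inverted under Mitsunobu conditions), is esterified with tosylacetic acid (DCC, DMAP) to the tosylacetate F4. A decarboxylative Claisen rearrangement (N,O-bis(trimethylsilyl)acetamide, KOAc cat., toluene, 110 °C) transfers the CH2Ts group suprafacially from the C7 oxygen to C9 and gives the homoallylic sulfone F5. mCPBA epoxidises C7=C8 anti to that group (epoxy sulfone F6), and LiEt3BH opens the oxirane at C7 to the C8α-hydroxy sulfone F7. Alcohol 20 is converted into the allylic bromide F8 (CBr4, PPh3). The dianion of F7 (n-BuLi, 2 equiv, THF/HMPA, −78 °C) is alkylated with F8 at C11 to the sulfone F9, and Na(Hg)/Na2HPO4 in MeOH removes the sulfonyl group to give 32. The C9 configuration then follows from the C7 carbinol by a sigmatropic shift, and the C8 hydroxyl is made before any chain alkene is present.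

**Step 21.**
- Risk: loss of the C8 oxygen by elimination at the diazene stage, or α-ketol rearrangement while the hindered C7 carbonyl is being condensed in step 20.
- Fallback (sets out from 29, returns at 32): NaBH4 (MeOH, 0 °C) reduces 29 to the 7,8-diol F10. PhOC(S)Cl/pyridine/DMAP (CH2Cl2, 0 °C) acylates only the secondary hydroxyl to the thionocarbonate F11. Barton–McCombie deoxygenation (Bu3SnH, AIBN, toluene, 100 °C, high stannane concentration so that the C7 radical is reduced before it can add to C13=C14) gives 32.

**Step 8.**
- Risk: slow hydrazone formation at the C9 carbonyl, which lies between the quaternary C10 and the oxirane, so that opening of the epoxide by hydrazine or azine formation takes over.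
- Fallback (sets out from 12, returns at 14): NaBH4/CeCl3 (MeOH, 0 °C) gives the epoxy alcohol F12. 1,1′-Thiocarbonyldiimidazole (CH2Cl2, reflux) gives the imidazolide F13. Bu3SnH/AIBN (benzene, 80 °C) generates the C9 radical, which opens the adjacent oxirane (the radical counterpart of the Wharton transposition) to 14 with the C7–O bond retained.

## Further compounds

F1 | step 5 | 6-allyl-5-(2-bromopropan-2-yl)-2,6-dimethylcyclohex-2-en-1-one (ring centres as in 6) | O=C1C(C)=CC[C@H](C(C)(C)Br)[C@]1(C)CC=C
F2 | step 5 | 5-(2-bromopropan-2-yl)-6-(3-hydroxypropyl)-2,6-dimethylcyclohex-2-en-1-one (ring centres as in 6) | O=C1C(C)=CC[C@H](C(C)(C)Br)[C@]1(C)CCCO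
F3 | step 5 | 3-[6-(2-bromopropan-2-yl)-1,3-dimethyl-2-oxocyclohex-3-en-1-yl]propanal (ring centres as in 9) | O=C1C(C)=CC[C@H](C(C)(C)Br)[C@]1(C)CCC=O
F4 | step 18 | C7 tosylacetate of 14 | CC1=C[C@@]2(C)CC[C@H](O[Si](C)(C)C(C)(C)C)C(C)(C)[C@H]2C[C@@H]1OC(=O)CS(=O)(=O)c3ccc(C)cc3
F5 | step 18 | A/B-cis 9-(tosylmethyl)-3-(tert-butyldimethylsilyloxy)-4,4,8,10-tetramethyl-Δ7-octalin (CH2Ts cis to CH3-10) | Cc1ccc(cc1)S(=O)(=O)C[C@@H]2[C@@]3(C)CC[C@H](O[Si](C)(C)C(C)(C)C)C(C)(C)[C@H]3CC=C2C
F6 | step 18 | 7α,8α-epoxide of F5 | Cc1ccc(cc1)S(=O)(=O)C[C@@H]2[C@@]3(C)CC[C@H](O[Si](C)(C)C(C)(C)C)C(C)(C)[C@H]3C[C@H]4O[C@@]24C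
F7 | step 18 | 8α-hydroxy C11 sulfone from F6 | Cc1ccc(cc1)S(=O)(=O)C[C@@H]2[C@@]3(C)CC[C@H](O[Si](C)(C)C(C)(C)C)C(C)(C)[C@H]3CC[C@@]2(C)O
F8 | step 18 | {[(2E,6E,10E)-12-bromo-2,6,10-trimethyldodeca-2,6,10-trien-1-yl]oxy}(tert-butyl)dimethylsilane | BrC/C=C(\C)CC/C=C(\C)CC/C=C(\C)CO[Si](C)(C)C(C)(C)C
F9 | step 18 | 11-tosyl derivative of 32 (C11 not assigned; removed in the next operation) | CC(C)(C)[Si](C)(C)OC/C(C)=C/CC/C(C)=C/CC/C(C)=C/CC(S(=O)(=O)c1ccc(C)cc1)[C@@H]2[C@@]3(C)CC[C@H](O[Si](C)(C)C(C)(C)C)C(C)(C)[C@H]3CC[C@@]2(C)O
F10 | step 21 | 7,8-diol from 29 (C7 not assigned; either epimer serves) | CC(C)(C)[Si](C)(C)OC/C(C)=C/CC/C(C)=C/CC/C(C)=C/CC[C@@H]1[C@@]2(C)CC[C@H](O[Si](C)(C)C(C)(C)C)C(C)(C)[C@H]2CC(O)[C@@]1(C)O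
F11 | step 21 | C7 O-phenyl thionocarbonate of F10 | CC(C)(C)[Si](C)(C)OC/C(C)=C/CC/C(C)=C/CC/C(C)=C/CC[C@@H]1[C@@]2(C)CC[C@H](O[Si](C)(C)C(C)(C)C)C(C)(C)[C@H]2CC(OC(=S)Oc3ccccc3)[C@@]1(C)O
F12 | step 8 | 7,8-epoxy-9-ol from 12 (C9 not assigned; either epimer serves) | OC1[C@@]2(C)CC[C@H](O[Si](C)(C)C(C)(C)C)C(C)(C)[C@H]2C[C@@H]3O[C@@]31C
F13 | step 8 | C9 O-(imidazole-1-carbothioate) of F12 | S=C(OC1[C@@]2(C)CC[C@H](O[Si](C)(C)C(C)(C)C)C(C)(C)[C@H]2C[C@@H]3O[C@@]31C)n1ccnc1
A1 | alternative 1 | A/B-cis 4,4,8,10-tetramethyl-Δ8(9)-octalin-3-one | CC1=C[C@@]2(C)CCC(=O)C(C)(C)[C@H]2CC1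
A2 | alternative 1 | 2-ethenyl-1,3,3,5-tetramethylbicyclo[2.2.2]oct-5-en-2-ol (vinyl syn to the C5=C6 bridge) | C=C[C@]1(O)C(C)(C)[C@H]2CC[C@]1(C)C=C2C
A3 | alternative 1 | 2,4,6-trimethylphenol | Cc1cc(C)c(O)c(C)c1
A4 | alternative 2 | ethyl ester of the A/B-cis 3-(tert-butyldimethylsilyloxy)-8α-hydroxy-4,4,8,10-tetramethyldecalin-9-ylacetic acid | CCOC(=O)C[C@@H]1[C@@]2(C)CC[C@H](O[Si](C)(C)C(C)(C)C)C(C)(C)[C@H]2CC[C@@]1(C)O
A5 | alternative 2 | ring-A keto enoate: ethyl (E)-3-[cyclohexyl]acrylate with the C10 methyl, the 3-silyloxy-4,4-dimethyl pattern and a 3-oxobutyl chain at C5 | CCOC(=O)/C=C/[C@@]1(C)CC[C@H](O[Si](C)(C)C(C)(C)C)C(C)(C)[C@H]1CCC(C)=O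
A6 | alternative 2 | (S)-Wieland–Miescher ketone | C[C@]12CCC(=O)C=C1CCCC2=O
A7 | alternative 3 | A/B-cis 3-(tert-butyldimethylsilyloxy)-4,4,10-trimethyl-Δ2-octalin-9-one | O=C1[C@@]2(C)CC=C(O[Si](C)(C)C(C)(C)C)C(C)(C)[C@H]2CCC1
A8 | alternative 3 | 2-methylcyclohex-2-en-1-one | CC1=CCCCC1=O
A9 | alternative 3 | tert-butyldimethyl[(4-methylpenta-1,3-dien-3-yl)oxy]silane | C=CC(O[Si](C)(C)C(C)(C)C)=C(C)C
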